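**Retrosynthetic overview**

1. Target 18 ⇐ 17 by hydrogenolysis (five O-benzyl groups and the C8 bromine); 17 ⇐ 16 by Tamao–Fleming oxidation (C3–Si becomes C3–OH with retention, Si–O5 is cut).
2. 16 ⇐ resorcinol 13 + aldehyde 12 in one flask: Friedel–Crafts condensation, o-quinone methide formation, intramolecular oxa-[4+2]. This closes upper ring C and a temporary six-membered C–Si–O ring together and sets C2, C3 and C4.
3. 12 ⇐ phenol 8 + styrylsilyl chloride 11; 11 ⇐ alkyne 9 + silane 10 by hydrosilylation.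
4. 8 ⇐ (−)-epicatechin 1 by per-benzylation, C8 bromination (blocking group), C6 formylation and chelation-controlled 5-O-debenzylation. The formyl carbon becomes the interflavan carbon C4, so the 4→6 linkage is fixed before any coupling.
5. Ring order: epicatechin rings A, C and B are bought intact with both lower stereocentres; upper ring A comes from resorcinol and upper ring B from 9; upper ring C and the silicon ring close together in step 7; the silicon ring is excised in step 8.

Assumption: in step 4 the 5-O-benzyl ether (the ortho ether remote from bromine) is the one cleaved; the 7-hydroxy isomer would run through steps 6 to 8 in the same way and converge at 18.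

Assumption: one antipode of the phosphoric acid in step 7 will favour the desired diene face; whichever proves matched is used.

**Route**

Step 1
Reactants: 1 (−)-epicatechin
Product: 3 penta-O-benzylepicatechin, via tetrabenzyl ether 2 (not isolated)
Conditions: BnBr, K2CO3, DMF, 0 °C → rt; then NaH, n-Bu4NI (cat.), 0 °C → rt
Reagents that add atoms: benzyl bromide, BrCc1ccccc1
Why: Williamson etherification of the four phenoxides and then of the C3 alkoxide; no stereocentre is touched, and the phenols are alkylated before the strong base is added so that C2 cannot epimerise.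

Step 2
Reactants: 3 penta-O-benzylepicatechin
Product: 4 8-bromo-penta-O-benzylepicatechin
Conditions: NBS, CH2Cl2, −78 → 0 °C
Reagents that add atoms: N-bromosuccinimide, O=C1CCC(=O)N1Br
Why: electrophilic aromatic bromination, which in 5,7-dialkoxyflavans goes selectively to C8 and so blocks that position, leaving C6 as the only nucleophilic site of ring A.

Step 3
Reactants: 4 8-bromo-penta-O-benzylepicatechin
Product: 6 8-bromo-penta-O-benzylepicatechin-6-carbaldehyde, via iminium chloride 5 (not isolated)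
Conditions: POCl3, DMF, 70 °C; then H2O, rt
Reagents that add atoms: N,N-dimethylformamide, CN(C)C=O; water, O
Why: Vilsmeier–Haack formylation at the only free position of the phloroglucinol-type ring (C6, flanked by two alkoxy groups and para to the ring oxygen), the veratrole-type ring B being far less reactive.

Step 4
Reactants: 6 8-bromo-penta-O-benzylepicatechin-6-carbaldehyde
Product: 8 8-bromo-3,7,3',4'-tetra-O-benzyl-5-hydroxyepicatechin-6-carbaldehyde, via dichloroboryl ether 7 (not isolated)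
Conditions: BCl3 (1.1 equiv), CH2Cl2, −78 °C; then H2O
Reagents that add atoms: none
Why: chelation-controlled Lewis acid ether cleavage, in which BCl3 bound to the formyl oxygen removes one ortho benzyl group through a six-membered chelate that then protects against a second cleavage, while non-chelating benzyl ethers survive at −78 °C.

Step 5
Reactants: 9 1-(benzyloxy)-4-ethynylbenzene; 10 chlorodi(propan-2-yl)silane
Product: 11 chloro{(E)-2-[4-(benzyloxy)phenyl]ethenyl}di(propan-2-yl)silane
Conditions: Pt2[(CH2=CHSiMe2)2O]3 (0.1 mol %), P(t-Bu)3, THF, 0 °C → rt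
Reagents that add atoms: none
Why: platinum-catalysed syn hydrosilylation (Chalk–Harrod) of a terminal arylalkyne puts the bulky silyl group on the terminal carbon and gives the (E)-vinylsilane.

Step 6
Reactants: 8 8-bromo-3,7,3',4'-tetra-O-benzyl-5-hydroxyepicatechin-6-carbaldehyde; 11 chloro{(E)-2-[4-(benzyloxy)phenyl]ethenyl}di(propan-2-yl)silane
Product: 12 5-O-styrylsilyl ether of 8
Conditions: NaH, THF, 0 °C; then 11, 0 °C → rt
Reagents that add atoms: none
Why: O-silylation of the sodium phenoxide installs a temporary silicon tether (Stork-type) that holds the (E)-styryl unit next to C6.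

Step 7
Reactants: 12 5-O-styrylsilyl ether of 8; 13 resorcinol
Product: 16 silicon-bridged cycloadduct, via benzhydrol 14 (not isolated), via o-quinone methide 15 (not isolated)
Conditions: 13 (1.3 equiv), 3,3'-bis(2,4,6-triisopropylphenyl)-1,1'-binaphthyl-2,2'-diyl hydrogen phosphate (10 mol %; the antipode that gives 16), 5 Å MS, toluene, 0 → 40 °C
Reagents that add atoms: none
Why: Proposed new method: the acid condenses resorcinol C4 with the aldehyde (Friedel–Crafts hydroxyalkylation) and dehydrates benzhydrol 14 to the (E)-o-quinone methide 15, whose electron-poor 1-oxadiene is captured by the tethered electron-rich (E)-styryl unit in an intramolecular inverse-demand oxa-[4+2] (the silicon-bearing carbon, whose attack gives a cation both β to silicon and p-alkoxybenzylic, bonds to C4 and the quinone methide oxygen closes on the benzylic carbon), so that ring C and the six-membered oxasiline ring form together; the E-alkene fixes H2/H3 trans, the short tether with aryl-endo and silicon-exo approach fixes the trans ring fusion (H3/H4 trans, hence 2,4-cis), and the chiral phosphate hydrogen-bonded to the quinone methide oxygen selects the diene face, the minor face isomer being removed by chromatography; the closest known reactions are the Tietze domino Knoevenagel/hetero-Diels–Alder reaction, the citronellal–resorcinol route to hexahydrocannabinols and chiral Brønsted acid catalysed intramolecular o-quinone methide [4+2] cycloadditions.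

Step 8
Reactants: 16 silicon-bridged cycloadduct
Product: 17 partially benzylated 8-bromo dimer (free 3-OH and 7-OH on the new unit, free 5-OH on the epicatechin unit)
Conditions: 30 % H2O2, KF, KHCO3, THF/MeOH, rt → 40 °C
Reagents that add atoms: hydrogen peroxide, OO
Why: Tamao–Fleming oxidation, in which hydroperoxide adds to the aryloxy-activated silicon and the C3–Si bond migrates to oxygen with retention, excising the silicon ring and leaving the 3-OH trans to both aryl groups.

Step 9
Reactants: 17 partially benzylated 8-bromo dimer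
Product: 18 target
Conditions: H2 (1 atm), Pd(OH)2/C, NaOAc, THF/MeOH/H2O, rt
Reagents that add atoms: none
Why: catalytic hydrogenolysis removes the five benzyl ethers and the aryl bromine (HBr taken up by acetate) without touching the ring C–O bonds, the interflavan bond or any stereocentre, as is standard in procyanidin synthesis.

**Compound list**

1 | (−)-epicatechin, (2R,3R)-2-(3,4-dihydroxyphenyl)chromane-3,5,7-triol | c1c(O)cc2c(c1O)C[C@@H](O)[C@@H](c3ccc(O)c(O)c3)O2 | starting material

2 | (2R,3R)-5,7-bis(benzyloxy)-2-[3,4-bis(benzyloxy)phenyl]chroman-3-ol (tetrabenzyl ether) | c1c(OCc4ccccc4)cc2c(c1OCc4ccccc4)C[C@@H](O)[C@@H](c3ccc(OCc4ccccc4)c(OCc4ccccc4)c3)O2 | intermediate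

3 | (2R,3R)-3,5,7-tris(benzyloxy)-2-[3,4-bis(benzyloxy)phenyl]chromane (penta-O-benzylepicatechin) | c1c(OCc4ccccc4)cc2c(c1OCc4ccccc4)C[C@@H](OCc4ccccc4)[C@@H](c3ccc(OCc4ccccc4)c(OCc4ccccc4)c3)O2 | intermediate

4 | (2R,3R)-8-bromo-3,5,7-tris(benzyloxy)-2-[3,4-bis(benzyloxy)phenyl]chromane | c1c(OCc4ccccc4)c(Br)c2c(c1OCc4ccccc4)C[C@@H](OCc4ccccc4)[C@@H](c3ccc(OCc4ccccc4)c(OCc4ccccc4)c3)O2 | intermediate

5 | iminium chloride: C6–CH=N(CH3)2+ Cl− derivative of 4 | C[N+](C)=Cc1c(OCc4ccccc4)c(Br)c2c(c1OCc4ccccc4)C[C@@H](OCc4ccccc4)[C@@H](c3ccc(OCc4ccccc4)c(OCc4ccccc4)c3)O2.[Cl-] | intermediate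

6 | (2R,3R)-8-bromo-3,5,7-tris(benzyloxy)-2-[3,4-bis(benzyloxy)phenyl]chromane-6-carbaldehyde | O=Cc1c(OCc4ccccc4)c(Br)c2c(c1OCc4ccccc4)C[C@@H](OCc4ccccc4)[C@@H](c3ccc(OCc4ccccc4)c(OCc4ccccc4)c3)O2 | intermediate

7 | 5-O-dichloroboryl ether of 8 (boron chelated by the formyl oxygen) | O=Cc1c(OCc4ccccc4)c(Br)c2c(c1OB(Cl)Cl)C[C@@H](OCc4ccccc4)[C@@H](c3ccc(OCc4ccccc4)c(OCc4ccccc4)c3)O2 | intermediate

8 | (2R,3R)-8-bromo-3,7-bis(benzyloxy)-2-[3,4-bis(benzyloxy)phenyl]-5-hydroxychromane-6-carbaldehyde | O=Cc1c(OCc4ccccc4)c(Br)c2c(c1O)C[C@@H](OCc4ccccc4)[C@@H](c3ccc(OCc4ccccc4)c(OCc4ccccc4)c3)O2 | intermediate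

9 | 1-(benzyloxy)-4-ethynylbenzene | C#Cc1ccc(OCc2ccccc2)cc1 | starting material

10 | chlorodi(propan-2-yl)silane | CC(C)[SiH](Cl)C(C)C | starting material

11 | chloro{(E)-2-[4-(benzyloxy)phenyl]ethenyl}di(propan-2-yl)silane | CC(C)[Si](Cl)(C(C)C)/C=C/c1ccc(OCc2ccccc2)cc1 | intermediate

12 | 5-O-[{(E)-2-[4-(benzyloxy)phenyl]ethenyl}di(propan-2-yl)silyl] ether of 8 | O=Cc1c(OCc4ccccc4)c(Br)c2c(c1O[Si](C(C)C)(C(C)C)/C=C/c5ccc(OCc4ccccc4)cc5)C[C@@H](OCc4ccccc4)[C@@H](c3ccc(OCc4ccccc4)c(OCc4ccccc4)c3)O2 | intermediate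

13 | resorcinol (benzene-1,3-diol) | Oc1cccc(O)c1 | starting material

14 | benzhydrol: (2,4-dihydroxyphenyl)(C6 of 12)methanol, both carbinol epimers | OC(c6ccc(O)cc6O)c1c(OCc4ccccc4)c(Br)c2c(c1O[Si](C(C)C)(C(C)C)/C=C/c5ccc(OCc4ccccc4)cc5)C[C@@H](OCc4ccccc4)[C@@H](c3ccc(OCc4ccccc4)c(OCc4ccccc4)c3)O2 | intermediate

15 | (E)-o-quinone methide: 3-hydroxy-6-[(C6 of 12)methylidene]cyclohexa-2,4-dien-1-one | O=C1C=C(O)C=C/C1=C\c7c(OCc4ccccc4)c(Br)c2c(c7O[Si](C(C)C)(C(C)C)/C=C/c5ccc(OCc4ccccc4)cc5)C[C@@H](OCc4ccccc4)[C@@H](c3ccc(OCc4ccccc4)c(OCc4ccccc4)c3)O2 | intermediate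

16 | silicon-bridged cycloadduct: new (2R,3S,4S)-2-[4-(benzyloxy)phenyl]-7-hydroxychroman whose C4 is bonded to epicatechin C6 and whose C3 carries Si(i-Pr)2 bonded to epicatechin O5 (six-membered ring C4–C3–Si–O5–C5–C6, trans-fused to ring C; H2/H3 trans, H3/H4 trans); epicatechin unit (2R,3R), 8-bromo, 3,7,3',4'-tetra-O-benzyl | C(c5ccccc5)Oc1ccc([C@H]2Oc3cc(O)ccc3[C@@H](c6c(OCc7ccccc7)c(Br)c8c(c6O%10)C[C@@H](OCc7ccccc7)[C@@H](c4ccc(OCc7ccccc7)c(OCc7ccccc7)c4)O8)[C@@H]2[Si]%10(C(C)C)C(C)C)cc1 | intermediate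

17 | (2R,3S,4S)-2-[4-(benzyloxy)phenyl]-4-{(2R,3R)-8-bromo-3,7-bis(benzyloxy)-2-[3,4-bis(benzyloxy)phenyl]-5-hydroxychroman-6-yl}chromane-3,7-diol | C(c5ccccc5)Oc1ccc([C@H]2Oc3cc(O)ccc3[C@@H](c6c(OCc7ccccc7)c(Br)c8c(c6O)C[C@@H](OCc7ccccc7)[C@@H](c4ccc(OCc7ccccc7)c(OCc7ccccc7)c4)O8)[C@@H]2O)cc1 | intermediate

18 | (2R,3S,4S)-4-[(2R,3R)-2-(3,4-dihydroxyphenyl)-3,5,7-trihydroxychroman-6-yl]-2-(4-hydroxyphenyl)chromane-3,7-diol | Oc1ccc([C@H]2Oc3cc(O)ccc3[C@@H](c3c(O)cc4c(c3O)C[C@@H](O)[C@@H](c3ccc(O)c(O)c3)O4)[C@@H]2O)cc1 | target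

**Step count and risks**

Total step count: 9. Longest linear sequence: 8 steps (steps 1–4 and 6–9 from epicatechin); step 5 is a one-step side branch.

Steps most likely to fail:

Step 7 (condensation/cycloaddition cascade). The hindered, electron-rich aldehyde may condense slowly, the vinylsilane may protodesilylate or transfer its vinyl group instead of cyclising, and face selectivity is not proven. The fallback sets out from 4 and comes back at 18, giving up the tether. Purchased 2-hydroxy-4-(benzyloxy)benzaldehyde and 1-[4-(benzyloxy)phenyl]ethanone are condensed with HBF4·OEt2 in acetic acid to 7-(benzyloxy)-2-[4-(benzyloxy)phenyl]chromenylium tetrafluoroborate F1. Bromide 4 adds through C6 to C4 of this flavylium ion (K2CO3, MeCN) to give the 4-aryl-4H-chromene F2, whose C4 epimers are separated by chromatography. Hydroboration–oxidation (BH3·SMe2, then NaBO3·4H2O) adds H and OH syn to the enol ether from the face opposite the C4 aryl group and gives the all-trans per-benzylated flavan-3-ol F3. Hydrogenolysis under the conditions of step 9 then gives 18.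

Step 8 (Tamao–Fleming oxidation). The silane is β to the ring aryloxy group at a benzylic carbon, so fluoride or base may trigger Peterson-type ring opening instead of oxidation. The fallback sets out from 6 and comes back at 18, making the C3 oxygen from boron and without a tether. Alkyne 9 is hydroborated with pinacolborane ((C5H5)2ZrHCl cat.) to the (E)-styrylboronate F4. Aldehyde 6, resorcinol 13 and F4 are combined under the chiral acid of step 7 (as the enantiomer that gives F5), so that the o-quinone methide is trapped intermolecularly (boron-bearing carbon to C4, aryl endo) to give the 3-boryl flavan F5. NaBO3·4H2O oxidises the C–B bond with retention under conditions known to outrun β-elimination in flav-3-ene hydroboration products and gives the flavan-3-ol F6. Hydrogenolysis as in step 9 gives 18.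

Step 6 (silylation of the hindered, hydrogen-bonded phenol with the bulky chlorosilane). The fallback sets out from 8 and comes back at 12, building the tether in the reverse order. The phenoxide of 8 is silylated with the small chlorosilane 10 (NaH, THF) to the aryloxydi(propan-2-yl)silane F7, and the Si–H bond of F7 is then added to alkyne 9 by the platinum-catalysed hydrosilylation of step 5 to give 12.

**Further compounds**

F1 | step 7 | 7-(benzyloxy)-2-[4-(benzyloxy)phenyl]chromenylium tetrafluoroborate | F[B-](F)(F)F.C(c1ccccc1)Oc1ccc2ccc(-c3ccc(OCc4ccccc4)cc3)[o+]c2c1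

F2 | step 7 | 7-(benzyloxy)-2-[4-(benzyloxy)phenyl]-4-(C6 of 4)-4H-chromene, C4 configured as in 18 | C(c5ccccc5)Oc1ccc(C2Oc3cc(OCc5ccccc5)ccc3[C@@H](c6c(OCc7ccccc7)c(Br)c8c(c6OCc7ccccc7)C[C@@H](OCc7ccccc7)[C@@H](c4ccc(OCc7ccccc7)c(OCc7ccccc7)c4)O8)C=2)cc1

F3 | step 7 | (2R,3S,4S)-7-(benzyloxy)-2-[4-(benzyloxy)phenyl]-4-(C6 of 4)chroman-3-ol | C(c5ccccc5)Oc1ccc([C@H]2Oc3cc(OCc5ccccc5)ccc3[C@@H](c6c(OCc7ccccc7)c(Br)c8c(c6OCc7ccccc7)C[C@@H](OCc7ccccc7)[C@@H](c4ccc(OCc7ccccc7)c(OCc7ccccc7)c4)O8)[C@@H]2O)cc1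

F4 | step 8 | 2-{(E)-2-[4-(benzyloxy)phenyl]ethenyl}-4,4,5,5-tetramethyl-1,3,2-dioxaborolane | CC1(C)OB(/C=C/c2ccc(OCc3ccccc3)cc2)OC1(C)C

F5 | step 8 | 3-(pinacolboryl) flavan: as F6 with the boronate in place of the 3-OH, same spatial arrangement | C(c5ccccc5)Oc1ccc([C@H]2Oc3cc(O)ccc3[C@@H](c6c(OCc7ccccc7)c(Br)c8c(c6OCc7ccccc7)C[C@@H](OCc7ccccc7)[C@@H](c4ccc(OCc7ccccc7)c(OCc7ccccc7)c4)O8)[C@@H]2B9OC(C)(C)C(C)(C)O9)cc1

F6 | step 8 | (2R,3S,4S)-2-[4-(benzyloxy)phenyl]-4-(C6 of 4)chromane-3,7-diol | C(c5ccccc5)Oc1ccc([C@H]2Oc3cc(O)ccc3[C@@H](c6c(OCc7ccccc7)c(Br)c8c(c6OCc7ccccc7)C[C@@H](OCc7ccccc7)[C@@H](c4ccc(OCc7ccccc7)c(OCc7ccccc7)c4)O8)[C@@H]2O)cc1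

F7 | step 6 | 5-O-[di(propan-2-yl)silyl] ether of 8 | O=Cc1c(OCc4ccccc4)c(Br)c2c(c1O[SiH](C(C)C)C(C)C)C[C@@H](OCc4ccccc4)[C@@H](c3ccc(OCc4ccccc4)c(OCc4ccccc4)c3)O2
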